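C9–C10 is closed last by a stereoretentive sp3–sp2 coupling: the C10 secondary boronate of the left half (C10–C24) is handed to zinc and coupled with a (Z)-C9 alkenyl iodide that already carries the finished lactone (C1–C9); only desilylation follows.
Left half: C10, its methyl and C11 come from one linchpin, (R)-1,2-bis(pinacolboryl)propane, whose primary C–B bond is coupled first (C11–C12) with a 2-bromodiene grown from the oxane aldehyde (boron–Wittig for C14=C15, Suzuki coupling for C13–C14).
Ring A (oxane, closed first, step 8): syn-aldol (C20, C21), Felkin-controlled vinylogous Mukaiyama aldol (C19), Sharpless epoxidation (C16, C17), 6-exo epoxide opening by the C21 hydroxyl.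
Ring B (5,6-dihydro-2H-pyran-2-one, closed second, step 23): anti-carbomagnesiation of propargyl alcohol fixes the 8Z iodide, then Wittig, Brown allylation (C5), acryloylation and ring-closing metathesis.
Enabling feature: C10 is an unactivated secondary carbon (neighbours CH3, the C11 methylene and H, no β-heteroatom), so its C–B and C–Zn bonds hold their configuration; C9 is the unsubstituted terminus of the 6E,8Z-diene, so its C–I bond couples with retention; ring B tolerates an alkylzinc.

Key step: step 24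

Remark: positions are numbered C1 (lactone carbonyl) to C24 (propenyl methyl); the target is (5S,10R,16S,17R,19S,20R,21R) with 6E, 8Z, 12E, 14E and 22E alkenes; TBS = tert-butyldimethylsilyl, pin = pinacolato; where silylation changes CIP priorities the SMILES string is authoritative.

Step 1
Reactants: 1 (S)-4-benzyl-3-propanoyl-1,3-thiazolidine-2-thione; 2 (E)-but-2-enal
Product: 4 (S)-4-benzyl-3-[(2S,3R,4E)-3-hydroxy-2-methylhex-4-enoyl]-1,3-thiazolidine-2-thione, via titanium enolate 3 (not isolated)
Conditions: TiCl4 (1.05 equiv), i-Pr2NEt (1.1 equiv), N-methyl-2-pyrrolidone (1.0 equiv), CH2Cl2, 0 °C; then 2, −78 °C → 0 °C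
Reagents that add atoms: none
Why: Titanium-mediated Evans-syn aldol of an N-acyl thiazolidinethione, in which the chlorotitanium (Z)-enolate should react through a non-chelated Zimmerman–Traxler chair whose open face is fixed by the (S)-benzyl group, setting C20 and C21 (2,3-syn).

Step 2
Reactants: 4 aldol adduct
Product: 5 TBS ether of 4
Conditions: TBSOTf, 2,6-lutidine, CH2Cl2, 0 °C
Reagents that add atoms: tert-butyldimethylsilyl trifluoromethanesulfonate, CC(C)(C)[Si](C)(C)OS(=O)(=O)C(F)(F)F
Why: Silylation of a secondary alcohol with a silyl triflate, which touches no stereocentre.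

Step 3
Reactants: 5 silylated aldol adduct
Product: 6 (2S,3R,4E)-3-(tert-butyldimethylsilyloxy)-2-methylhex-4-enal
Conditions: i-Bu2AlH (1.5 equiv), CH2Cl2, −78 °C
Reagents that add atoms: none
Why: Direct half-reduction of the activated thiazolidinethione imide, which should stop at a stable aluminium hemiaminal and release the aldehyde and the auxiliary on work-up without epimerising the α-methyl centre at low temperature.

Step 4
Reactants: 7 methyl (E)-but-2-enoate
Product: 9 tert-butyl[(1-methoxybuta-1,3-dien-1-yl)oxy]dimethylsilane, via lithium dienolate 8 (not isolated)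
Conditions: LiN(i-Pr)2, DMPU, THF, −78 °C; then TBSCl
Reagents that add atoms: tert-butyldimethylsilyl chloride, CC(C)(C)[Si](C)(C)Cl
Why: γ-Deprotonation of the crotonate gives the extended dienolate, which is O-silylated (silyl ketene acetal formation); the ketene acetal geometry is inconsequential.

Step 5
Reactants: 6 aldehyde; 9 silyl dienol ether
Product: 10 methyl (2E,5S,6R,7R,8E)-7-(tert-butyldimethylsilyloxy)-5-hydroxy-6-methyldeca-2,8-dienoate
Conditions: B(C6F5)3 (1.0 equiv), i-PrOH (1.1 equiv), CH2Cl2/Et2O, −78 °C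
Reagents that add atoms: none
Why: Vinylogous Mukaiyama aldol reaction in which the borane-activated aldehyde should be attacked at the γ-carbon under Felkin–Anh control (attack anti to the C21 chain, the β-silyloxy group exerting little 1,3-induction), setting the C19 carbinol syn to the C20 methyl and giving the (E)-enoate.

Step 6
Reactants: 10 hydroxy enoate
Product: 11 (2E,5S,6R,7R,8E)-7-(tert-butyldimethylsilyloxy)-6-methyldeca-2,8-diene-1,5-diol
Conditions: i-Bu2AlH (3.5 equiv), CH2Cl2, −78 °C → −20 °C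
Reagents that add atoms: none
Why: 1,2-Reduction of an α,β-unsaturated ester to the allylic alcohol with an aluminium hydride.

Step 7
Reactants: 11 allylic alcohol
Product: 12 {(2S,3S)-3-[(2S,3R,4R,5E)-4-(tert-butyldimethylsilyloxy)-2-hydroxy-3-methylhept-5-en-1-yl]oxiran-2-yl}methanol
Conditions: Ti(Oi-Pr)4 (0.2 equiv), L-(+)-diisopropyl tartrate (0.24 equiv), t-BuOOH, 4 Å molecular sieves, CH2Cl2, −20 °C
Reagents that add atoms: tert-butyl hydroperoxide, CC(C)(C)OO
Why: Sharpless asymmetric epoxidation, in which L-(+)-tartrate should deliver oxygen to the face of the (E)-allylic alcohol that gives the (2S,3S)-epoxy alcohol (reagent control), setting C16 and the pre-inversion configuration at C17.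

Step 8
Reactants: 12 epoxy silyl ether
Product: 14 (S)-1-[(2R,4S,5R,6R)-4-hydroxy-5-methyl-6-[(E)-prop-1-en-1-yl]oxan-2-yl]ethane-1,2-diol, via epoxy triol 13 (not isolated)
Conditions: Bu4NF, THF, 0 °C → rt; then camphorsulfonic acid (0.1 equiv), CH2Cl2, 0 °C → rt
Reagents that add atoms: none
Why: Fluoride desilylation frees the C21 hydroxyl, which should open the epoxide under acid catalysis in the 6-exo-tet mode at C17 with inversion (Baldwin-favoured over 7-endo, no cation-stabilising group at C16), closing the 2,6-cis oxane and revealing the C16 hydroxyl.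

Step 9
Reactants: 14 oxane triol
Product: 15 tris-TBS ether of 14
Conditions: TBSOTf (3.5 equiv), 2,6-lutidine, CH2Cl2, −78 °C → 0 °C
Reagents that add atoms: tert-butyldimethylsilyl trifluoromethanesulfonate, CC(C)(C)[Si](C)(C)OS(=O)(=O)C(F)(F)F
Why: Exhaustive silylation with a silyl triflate, reactive enough for the axial C19 hydroxyl.

Step 10
Reactants: 15 tris-silyl ether
Product: 16 primary alcohol (C15–OH free; C16 and C19 TBS ethers kept)
Conditions: HF·pyridine, pyridine, THF, 0 °C
Reagents that add atoms: none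
Why: Selective protodesilylation, since the unhindered primary silyl ether is cleaved much faster than the two secondary ones.

Step 11
Reactants: 16 primary alcohol
Product: 17 α-silyloxy aldehyde (C15 aldehyde)
Conditions: Dess–Martin periodinane, CH2Cl2, 0 °C → rt
Reagents that add atoms: none
Why: Dess–Martin oxidation under near-neutral conditions, which should not epimerise the α-silyloxy centre C16.

Step 12
Reactants: 17 aldehyde; 18 2,2'-methylenebis(4,4,5,5-tetramethyl-1,3,2-dioxaborolane)
Product: 20 (E)-alkenyl pinacol boronate (C14–B), via lithiated bis(boronate) 19 (not isolated)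
Conditions: 18 (1.3 equiv), lithium 2,2,6,6-tetramethylpiperidide (LiTMP), THF, 0 °C; then 17, −78 °C → rt
Reagents that add atoms: none
Why: Boron–Wittig reaction, in which the stabilised α-diboryl carbanion adds to the aldehyde and syn-eliminates a borate to give the (E)-alkenyl boronate without epimerising C16.

Step 13
Reactants: 21 propyne
Product: 22 (E)-2-bromo-1-iodoprop-1-ene
Conditions: IBr, CH2Cl2, −78 °C → 0 °C
Reagents that add atoms: iodine monobromide, BrI
Why: Electrophilic anti-addition across the alkyne through an iodonium ion (iodine to the terminal carbon, bromide to the internal carbon), giving the (E)-dihalide.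

Step 14
Reactants: 20 alkenyl boronate; 22 (E)-2-bromo-1-iodoprop-1-ene
Product: 23 (12E,14E)-2-bromodiene (C12–Br)
Conditions: Pd(PPh3)4 (5 mol %), aq. KOH, THF, rt
Reagents that add atoms: none
Why: Suzuki–Miyaura coupling in which zerovalent palladium should insert into the C–I bond far faster than into the C–Br bond, with retention of both alkene geometries.

Step 15
Reactants: 24 2,4,6-triisopropylbenzoic acid
Product: 25 ethyl 2,4,6-triisopropylbenzoate
Conditions: EtI, K2CO3, DMF, rt
Reagents that add atoms: iodoethane, CCI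
Why: O-Alkylation of the carboxylate (SN2), giving the hindered benzoate needed for directed α-lithiation.

Step 16
Reactants: 25 ethyl 2,4,6-triisopropylbenzoate; 18 2,2'-methylenebis(4,4,5,5-tetramethyl-1,3,2-dioxaborolane)
Product: 28 (R)-2,2'-(propane-1,2-diyl)bis(4,4,5,5-tetramethyl-1,3,2-dioxaborolane), via lithiated benzoate 26 (not isolated), via boronate complex 27 (not isolated)
Conditions: s-BuLi, (−)-sparteine, Et2O, −78 °C; then 18 (2 equiv), −78 °C → 35 °C
Reagents that add atoms: none
Why: Lithiation–borylation (sparteine-mediated removal of the pro-S α-hydrogen, borylation with retention, then 1,2-metallate rearrangement of the boryl-methyl group with inversion at carbon), which should set the future C10 centre as R under reagent control.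

Step 17
Reactants: 23 bromodiene; 28 (R)-1,2-bis(boronate)
Product: 29 left-half secondary boronate (C10–Bpin, R)
Conditions: Pd(OAc)2 (2 mol %), RuPhos (2 mol %), KOH (3 equiv), THF/H2O 10:1, 70 °C
Reagents that add atoms: none
Why: Chemoselective Suzuki–Miyaura coupling of a vicinal bis(boronate), in which only the primary C–B bond (activated by the neighbouring boronate) should transmetalate, leaving the secondary C–B bond and its configuration intact and retaining the 12E geometry.

Step 18
Reactants: 30 prop-2-yn-1-ol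
Product: 32 (Z)-3-iodo-2-methylprop-2-en-1-ol, via alkenylmagnesium alkoxide 31 (not isolated)
Conditions: MeMgBr (2.5 equiv), CuI (10 mol %), THF, −10 °C → rt; then I2, −78 °C → 0 °C
Reagents that add atoms: methylmagnesium bromide, C[Mg]Br; iodine, II
Why: Copper-catalysed anti-carbomagnesiation of the propargylic alkoxide (the magnesium ends cis to the CH2O group through chelation) followed by iodinolysis with retention, fixing the future 8Z geometry.

Step 19
Reactants: 32 (Z)-iodo allylic alcohol
Product: 33 (Z)-3-iodo-2-methylprop-2-enal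
Conditions: MnO2, CH2Cl2, rt, dark
Reagents that add atoms: none
Why: Neutral allylic oxidation with manganese dioxide, which should not isomerise the (Z)-β-iodoenal.

Step 20
Reactants: 33 (Z)-iodoenal; 34 (triphenyl-λ5-phosphanylidene)acetaldehyde
Product: 35 (2E,4Z)-5-iodo-4-methylpenta-2,4-dienal
Conditions: CH2Cl2, rt
Reagents that add atoms: none
Why: Wittig olefination with a stabilised formyl ylide, which should give the (E)-enal (the 6E alkene).

Step 21
Reactants: 35 dienal; 36 (−)-B-allyldiisopinocampheylborane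
Product: 38 (4S,5E,7Z)-8-iodo-7-methylocta-1,5,7-trien-4-ol, via borinate 37 (not isolated)
Conditions: Et2O, −78 °C; then NaOH, H2O2, 0 °C → rt
Reagents that add atoms: none
Why: Brown asymmetric allylboration through a chair transition state, in which the reagent derived from (+)-α-pinene should attack the si face of the aldehyde and set C5 as S.

Step 22
Reactants: 38 homoallylic alcohol; 39 prop-2-enoyl chloride
Product: 40 (4S,5E,7Z)-8-iodo-7-methylocta-1,5,7-trien-4-yl prop-2-enoate
Conditions: Et3N, 4-dimethylaminopyridine (cat.), CH2Cl2, −20 °C → 0 °C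
Reagents that add atoms: none
Why: Acylation of a secondary alcohol with an acid chloride.

Step 23
Reactants: 40 acrylate
Product: 41 (S)-6-[(1E,3Z)-4-iodo-3-methylbuta-1,3-dien-1-yl]-5,6-dihydro-2H-pyran-2-one
Conditions: second-generation Grubbs catalyst RuCl2(=CHPh)(H2IMes)(PCy3) (5 mol %), CH2Cl2, 40 °C
Reagents that add atoms: none
Why: Ring-closing metathesis between the acrylate and the terminal alkene should close the six-membered unsaturated lactone, the trisubstituted iododiene being too hindered and electron-poor to compete.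

Step 24
Reactants: 29 left-half secondary boronate; 41 right-half (Z)-alkenyl iodide
Product: 44 16,19-bis-O-TBS ether of the target, via boronate complex 42 (not isolated), via alkylzinc acetate 43 (not isolated)
Conditions: t-BuLi (1.1 equiv), THF, −78 °C; Zn(OAc)2 (1.2 equiv), −78 °C → 0 °C; then 41 (1.1 equiv), Pd(OAc)2 (5 mol %), CPhos (10 mol %), THF, 0 °C → rt
Reagents that add atoms: none
Why: tert-Butyllithium adds to boron of 29 to give complex 42, whose secondary C10–B bond should pass to zinc with retention (the tert-butyl group is a non-transferable ligand), and the alkylzinc 43 then enters a Negishi cycle in which zerovalent palladium inserts into the C9–I bond of 41 with retention of the (Z)-geometry, transmetalates with retention at C10 and reductively eliminates. The closest known reaction types are the stereoretentive boron-to-zinc exchange of secondary alkylboron compounds and the stereoretentive Negishi coupling of configurationally defined secondary alkylzinc reagents with alkenyl iodides. No ring is closed in this step; the oxane and the dihydropyranone are carried through intact. No new stereocentre is formed: C10 (R) comes from step 16 and the 8Z alkene from step 18, and the step only has to transfer both without loss. The selectivity needed is retention at C10 against β-hydride elimination and chain-walking toward the allylic C11 hydrogens, and against Z-to-E isomerisation of the dienylpalladium; the substrate helps because C10 carries no β-heteroatom and no adjacent π-system, and a bulky biarylphosphine makes reductive elimination fast. Chemoselectivity rests on the low basicity and nucleophilicity of the alkylzinc, which should leave the unsaturated lactone and the silyl ethers untouched.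

Step 25
Reactants: 44 bis-silyl ether
Product: 45 target (CNP0248490.1)
Conditions: HF·pyridine, pyridine, THF, 0 °C → rt
Reagents that add atoms: none
Why: Global protodesilylation with buffered hydrogen fluoride, which should spare the unsaturated lactone, the allylic alcohol and the polyene.

Compound list
1 | (S)-4-benzyl-3-propanoyl-1,3-thiazolidine-2-thione | CCC(=O)N1[C@@H](Cc2ccccc2)CSC1=S | starting material
2 | (E)-but-2-enal | C/C=C/C=O | starting material
3 | chlorotitanium (Z)-enolate of 1 | C/C=C(\O[Ti](Cl)(Cl)Cl)N1[C@@H](Cc2ccccc2)CSC1=S | intermediate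
4 | (S)-4-benzyl-3-[(2S,3R,4E)-3-hydroxy-2-methylhex-4-enoyl]-1,3-thiazolidine-2-thione | C/C=C/[C@@H](O)[C@H](C)C(=O)N1[C@@H](Cc2ccccc2)CSC1=S | intermediate
5 | TBS ether of 4 | C/C=C/[C@@H](O[Si](C)(C)C(C)(C)C)[C@H](C)C(=O)N1[C@@H](Cc2ccccc2)CSC1=S | intermediate
6 | (2S,3R,4E)-3-(tert-butyldimethylsilyloxy)-2-methylhex-4-enal | C/C=C/[C@@H](O[Si](C)(C)C(C)(C)C)[C@H](C)C=O | intermediate
7 | methyl (E)-but-2-enoate | C/C=C/C(=O)OC | starting material
8 | lithium dienolate of 7 | C=CC=C(OC)O[Li] | intermediate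
9 | tert-butyl[(1-methoxybuta-1,3-dien-1-yl)oxy]dimethylsilane | C=CC=C(OC)O[Si](C)(C)C(C)(C)C | intermediate
10 | methyl (2E,5S,6R,7R,8E)-7-(tert-butyldimethylsilyloxy)-5-hydroxy-6-methyldeca-2,8-dienoate | C/C=C/[C@@H](O[Si](C)(C)C(C)(C)C)[C@H](C)[C@@H](O)C/C=C/C(=O)OC | intermediate
11 | (2E,5S,6R,7R,8E)-7-(tert-butyldimethylsilyloxy)-6-methyldeca-2,8-diene-1,5-diol | C/C=C/[C@@H](O[Si](C)(C)C(C)(C)C)[C@H](C)[C@@H](O)C/C=C/CO | intermediate
12 | {(2S,3S)-3-[(2S,3R,4R,5E)-4-(tert-butyldimethylsilyloxy)-2-hydroxy-3-methylhept-5-en-1-yl]oxiran-2-yl}methanol | C/C=C/[C@@H](O[Si](C)(C)C(C)(C)C)[C@H](C)[C@@H](O)C[C@@H]1O[C@H]1CO | intermediate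
13 | {(2S,3S)-3-[(2S,3R,4R,5E)-2,4-dihydroxy-3-methylhept-5-en-1-yl]oxiran-2-yl}methanol | C/C=C/[C@@H](O)[C@H](C)[C@@H](O)C[C@@H]1O[C@H]1CO | intermediate
14 | (S)-1-[(2R,4S,5R,6R)-4-hydroxy-5-methyl-6-[(E)-prop-1-en-1-yl]oxan-2-yl]ethane-1,2-diol | C/C=C/[C@H]1O[C@@H]([C@@H](O)CO)C[C@H](O)[C@H]1C | intermediate
15 | tris-TBS ether of 14 | C/C=C/[C@H]1O[C@@H]([C@@H](O[Si](C)(C)C(C)(C)C)CO[Si](C)(C)C(C)(C)C)C[C@H](O[Si](C)(C)C(C)(C)C)[C@H]1C | intermediate
16 | 15 with the primary (C15) hydroxyl free | C/C=C/[C@H]1O[C@@H]([C@@H](O[Si](C)(C)C(C)(C)C)CO)C[C@H](O[Si](C)(C)C(C)(C)C)[C@H]1C | intermediate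
17 | C15 aldehyde from 16 | C/C=C/[C@H]1O[C@@H]([C@@H](O[Si](C)(C)C(C)(C)C)C=O)C[C@H](O[Si](C)(C)C(C)(C)C)[C@H]1C | intermediate
18 | 2,2'-methylenebis(4,4,5,5-tetramethyl-1,3,2-dioxaborolane) | C(B1OC(C)(C)C(C)(C)O1)B1OC(C)(C)C(C)(C)O1 | starting material
19 | lithiated 18 | [Li]C(B1OC(C)(C)C(C)(C)O1)B1OC(C)(C)C(C)(C)O1 | intermediate
20 | (E)-alkenyl pinacol boronate (C14–B) | C/C=C/[C@H]1O[C@@H]([C@@H](O[Si](C)(C)C(C)(C)C)/C=C/B2OC(C)(C)C(C)(C)O2)C[C@H](O[Si](C)(C)C(C)(C)C)[C@H]1C | intermediate
21 | propyne | CC#C | starting material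
22 | (E)-2-bromo-1-iodoprop-1-ene | Br/C(C)=C/I | intermediate
23 | (12E,14E)-2-bromodiene (C12–Br) | C/C=C/[C@H]1O[C@@H]([C@@H](O[Si](C)(C)C(C)(C)C)/C=C/C=C(\C)Br)C[C@H](O[Si](C)(C)C(C)(C)C)[C@H]1C | intermediate
24 | 2,4,6-triisopropylbenzoic acid | CC(C)c1cc(C(C)C)c(C(=O)O)c(C(C)C)c1 | starting material
25 | ethyl 2,4,6-triisopropylbenzoate | CCOC(=O)c1c(C(C)C)cc(C(C)C)cc1C(C)C | intermediate
26 | (S)-1-lithioethyl 2,4,6-triisopropylbenzoate (sparteine complex) | C[C@H]([Li])OC(=O)c1c(C(C)C)cc(C(C)C)cc1C(C)C | intermediate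
27 | lithium boronate complex of 26 and 18 | [Li+].C[C@@H](OC(=O)c1c(C(C)C)cc(C(C)C)cc1C(C)C)[B-]1(CB2OC(C)(C)C(C)(C)O2)OC(C)(C)C(C)(C)O1 | intermediate
28 | (R)-2,2'-(propane-1,2-diyl)bis(4,4,5,5-tetramethyl-1,3,2-dioxaborolane) | C[C@H](CB1OC(C)(C)C(C)(C)O1)B1OC(C)(C)C(C)(C)O1 | intermediate
29 | left-half secondary boronate (C10–Bpin, R) | C/C=C/[C@H]1O[C@@H]([C@@H](O[Si](C)(C)C(C)(C)C)/C=C/C=C(\C)C[C@@H](C)B2OC(C)(C)C(C)(C)O2)C[C@H](O[Si](C)(C)C(C)(C)C)[C@H]1C | intermediate
30 | prop-2-yn-1-ol | C#CCO | starting material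
31 | (Z)-alkenylmagnesium alkoxide | Br[Mg]OC/C(C)=C\[Mg]Br | intermediate
32 | (Z)-3-iodo-2-methylprop-2-en-1-ol | OC/C(C)=C\I | intermediate
33 | (Z)-3-iodo-2-methylprop-2-enal | O=C/C(C)=C\I | intermediate
34 | (triphenyl-λ5-phosphanylidene)acetaldehyde | O=CC=P(c1ccccc1)(c1ccccc1)c1ccccc1 | starting material
35 | (2E,4Z)-5-iodo-4-methylpenta-2,4-dienal | O=C/C=C/C(C)=C\I | intermediate
36 | (−)-B-allyldiisopinocampheylborane | C=CCB([C@@H]1C[C@@H]2C[C@H]([C@H]1C)C2(C)C)[C@@H]1C[C@@H]2C[C@H]([C@H]1C)C2(C)C | starting material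
37 | diisopinocampheylborinate of 38 | I/C=C(C)\C=C\[C@@H](OB([C@@H]1C[C@@H]2C[C@H]([C@H]1C)C2(C)C)[C@@H]1C[C@@H]2C[C@H]([C@H]1C)C2(C)C)CC=C | intermediate
38 | (4S,5E,7Z)-8-iodo-7-methylocta-1,5,7-trien-4-ol | I/C=C(C)\C=C\[C@@H](O)CC=C | intermediate
39 | prop-2-enoyl chloride | C=CC(=O)Cl | starting material
40 | (4S,5E,7Z)-8-iodo-7-methylocta-1,5,7-trien-4-yl prop-2-enoate | I/C=C(C)\C=C\[C@@H](OC(=O)C=C)CC=C | intermediate
41 | (S)-6-[(1E,3Z)-4-iodo-3-methylbuta-1,3-dien-1-yl]-5,6-dihydro-2H-pyran-2-one | I/C=C(C)\C=C\[C@@H]1CC=CC(=O)O1 | intermediate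
42 | lithium tert-butyl boronate complex of 29 | [Li+].C/C=C/[C@H]1O[C@@H]([C@@H](O[Si](C)(C)C(C)(C)C)/C=C/C=C(\C)C[C@@H](C)[B-]2(C(C)(C)C)OC(C)(C)C(C)(C)O2)C[C@H](O[Si](C)(C)C(C)(C)C)[C@H]1C | intermediate
43 | secondary alkylzinc acetate (C10–Zn) | C/C=C/[C@H]1O[C@@H]([C@@H](O[Si](C)(C)C(C)(C)C)/C=C/C=C(\C)C[C@@H](C)[Zn]OC(C)=O)C[C@H](O[Si](C)(C)C(C)(C)C)[C@H]1C | intermediate
44 | 16,19-bis-O-TBS ether of the target | C/C=C/[C@H]1O[C@@H]([C@@H](O[Si](C)(C)C(C)(C)C)/C=C/C=C(\C)C[C@@H](C)/C=C(C)\C=C\[C@@H]2CC=CC(=O)O2)C[C@H](O[Si](C)(C)C(C)(C)C)[C@H]1C | intermediate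
45 | CNP0248490.1 | C/C=C/[C@H]1O[C@@H]([C@@H](O)/C=C/C=C(\C)C[C@@H](C)/C=C(C)\C=C\[C@@H]2CC=CC(=O)O2)C[C@H](O)[C@H]1C | target

Total step count: 25. Longest linear sequence: 15 steps (1, 2, 3, 5, 6, 7, 8, 9, 10, 11, 12, 14, 17, 24, 25).

Steps most likely to fail

Step 24. What may go wrong: erosion of configuration at C10 during the boron-to-zinc exchange, β-hydride elimination and chain-walking of the secondary alkylpalladium toward C11, or Z-to-E isomerisation of the dienylpalladium. The fallback sets out from 29 and returns at 44; it uses a Zweifel olefination with a non-conjugated alkenyllithium and builds the lactone afterwards. Prop-2-yn-1-ol 30 is carboaluminated and iodinated (AlMe3, Cp2ZrCl2 cat.; then I2) to (E)-3-iodo-2-methylprop-2-en-1-ol F1 and silylated (TBSCl, imidazole) to its TBS ether F2. Iodine–lithium exchange on F2 (t-BuLi, −78 °C), addition of 29, then I2 and NaOMe should give the (Z)-allylic silyl ether F3 (anti 1,2-migration with retention at C10, anti elimination with inversion of the alkene geometry). HF·pyridine at 0 °C frees the primary allylic alcohol F4, MnO2 gives the (Z)-enal F5, Wittig reaction with 34 gives the dienal F6, Brown allylation with 36 gives the homoallylic alcohol F7, acylation with 39 gives the acrylate F8, and ring-closing metathesis with the second-generation Grubbs catalyst gives 44.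

Step 17. What may go wrong: protodeboronation of 28, transmetalation of the secondary instead of the primary C–B bond, or slow oxidative addition into the hindered bromodiene accompanied by hydroxide-induced silyl migration. The fallback sets out from 23 and returns at 29. Negishi coupling of 23 with (pinacolatoboryl)methylzinc iodide (from commercial 2-(iodomethyl)-4,4,5,5-tetramethyl-1,3,2-dioxaborolane and zinc; Pd(PPh3)4) should give the allylic boronate F9. F9 is then homologated with the lithiated benzoate 26 (made as in step 16) by lithiation–borylation; 1,2-migration of the C11 methylene inserts the methyl-bearing C10 with the same R sense and gives 29.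

Step 14. What may go wrong: competing oxidative addition into the C–Br bond of 22 or of the product (oligomers), protodeboronation of 20, and loss of the volatile dihalide. The fallback sets out from 17 and returns at 23. Takai iodo-olefination of 17 (CrCl2, CHI3) should give the (E)-vinyl iodide F10, and Sonogashira coupling with propyne 21 (Pd(PPh3)2Cl2, CuI, Et3N) gives the enyne F11. Hydrozirconation with Cp2Zr(H)Cl (syn addition, zirconium on the methyl-bearing carbon) followed by N-bromosuccinimide gives 23 with retention.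

Further compounds
F1 | step 24 | (E)-3-iodo-2-methylprop-2-en-1-ol | OC/C(C)=C/I
F2 | step 24 | tert-butyl{[(E)-3-iodo-2-methylprop-2-en-1-yl]oxy}dimethylsilane | CC(C)(C)[Si](C)(C)OC/C(C)=C/I
F3 | step 24 | (Z)-allylic silyl ether (C7–OTBS, 8Z, C10 R) | C/C=C/[C@H]1O[C@@H]([C@@H](O[Si](C)(C)C(C)(C)C)/C=C/C=C(\C)C[C@@H](C)/C=C(C)\CO[Si](C)(C)C(C)(C)C)C[C@H](O[Si](C)(C)C(C)(C)C)[C@H]1C
F4 | step 24 | (Z)-allylic alcohol (C7–OH) | C/C=C/[C@H]1O[C@@H]([C@@H](O[Si](C)(C)C(C)(C)C)/C=C/C=C(\C)C[C@@H](C)/C=C(C)\CO)C[C@H](O[Si](C)(C)C(C)(C)C)[C@H]1C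
F5 | step 24 | (Z)-enal (C7 aldehyde) | C/C=C/[C@H]1O[C@@H]([C@@H](O[Si](C)(C)C(C)(C)C)/C=C/C=C(\C)C[C@@H](C)/C=C(C)\C=O)C[C@H](O[Si](C)(C)C(C)(C)C)[C@H]1C
F6 | step 24 | (6E,8Z)-dienal (C5 aldehyde) | C/C=C/[C@H]1O[C@@H]([C@@H](O[Si](C)(C)C(C)(C)C)/C=C/C=C(\C)C[C@@H](C)/C=C(C)\C=C\C=O)C[C@H](O[Si](C)(C)C(C)(C)C)[C@H]1C
F7 | step 24 | (5S)-homoallylic alcohol | C/C=C/[C@H]1O[C@@H]([C@@H](O[Si](C)(C)C(C)(C)C)/C=C/C=C(\C)C[C@@H](C)/C=C(C)\C=C\[C@@H](O)CC=C)C[C@H](O[Si](C)(C)C(C)(C)C)[C@H]1C
F8 | step 24 | acrylate of F7 | C/C=C/[C@H]1O[C@@H]([C@@H](O[Si](C)(C)C(C)(C)C)/C=C/C=C(\C)C[C@@H](C)/C=C(C)\C=C\[C@@H](OC(=O)C=C)CC=C)C[C@H](O[Si](C)(C)C(C)(C)C)[C@H]1C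
F9 | step 17 | allylic pinacol boronate (C11–B) | C/C=C/[C@H]1O[C@@H]([C@@H](O[Si](C)(C)C(C)(C)C)/C=C/C=C(\C)CB2OC(C)(C)C(C)(C)O2)C[C@H](O[Si](C)(C)C(C)(C)C)[C@H]1C
F10 | step 14 | (E)-vinyl iodide (C14–I) | C/C=C/[C@H]1O[C@@H]([C@@H](O[Si](C)(C)C(C)(C)C)/C=C/I)C[C@H](O[Si](C)(C)C(C)(C)C)[C@H]1C
F11 | step 14 | (E)-enyne (C12≡C13) | C/C=C/[C@H]1O[C@@H]([C@@H](O[Si](C)(C)C(C)(C)C)/C=C/C#CC)C[C@H](O[Si](C)(C)C(C)(C)C)[C@H]1C
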